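Retrosynthesis, first cut: the C7–CH2 bond between the methylene bridge and the quinone methide half (conjugate addition of decarboxycitrinin to the ortho-quinone methide of the lactone half). Both halves go back to one (3R,4S)-3,4,5-trimethylisochroman, whose C1 is oxidised to the lactol and then either dehydrated (quinone methide) or oxidised (lactone).
Second cut: in that isochroman the C4a–C4 bond of the pyran ring is cut and C4a is re-attached to C3. The precursor is a 1-(1-mesyloxyethyl)phthalan, a five-membered benzo-fused ether made from an aryllithium, (S)-lactaldehyde and a benzylic CH2OH.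
Enabling feature: C4a is meta to both ring oxygens O6 and O8, so no Friedel–Crafts closure can reach it. C3, next to C4, carries the ring oxygen O2, and a lone pair of O2 can push the arene from C3 to C4 (1,2-aryl shift), which enlarges the five-membered ring to the six-membered pyran ring.
Forward order: pentasubstituted arene (two Vilsmeier–Haack formylations), phthalan ring, ring enlargement with methylation to the pyran ring, divergence at the lactol, Mannich activation of the lactone half, methylene bridge last.
Stereochemistry: C4 and C4' come from (S)-lactaldehyde by inversion in the aryl shift. C3 and C3' come from methyl transfer anti to the C4 methyl group in the same step. No later step touches these four centres.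

Key step: step 9

Remark: atoms carry the isochroman numbering of the target halves (C1, O2, C3, C4, C4a, C5 to C8, C8a; primes for the lactone half), also in earlier intermediates, and the quinone methides are drawn as the 6-hydroxy-8-oxo tautomer of the target SMILES.

Step 1
Reactants: 1 5-bromoresorcinol (5-bromobenzene-1,3-diol)
Product: 2 1,3-bis(benzyloxy)-5-bromobenzene
Conditions: BnBr (2.2 equiv), K2CO3, DMF, rt
Reagents that add atoms: benzyl bromide BrCc1ccccc1
Why: Williamson ether synthesis caps both phenols as benzyl ethers, which should tolerate POCl3, n-BuLi, AlMe3 and DDQ and can be removed later by BCl3 or by hydrogenolysis.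

Step 2
Reactants: 2 1,3-bis(benzyloxy)-5-bromobenzene
Product: 3 2,4-bis(benzyloxy)-6-bromobenzaldehyde
Conditions: POCl3, DMF, 0 °C to 80 °C; then H2O
Reagents that add atoms: N,N-dimethylformamide CN(C)C=O; water O
Why: Vilsmeier–Haack formylation of a 5-substituted resorcinol diether goes para to one alkoxy group and ortho to the other, next to bromine and not between the two alkoxy groups, and the new carbon becomes the C5 methyl group.

Step 3
Reactants: 3 2,4-bis(benzyloxy)-6-bromobenzaldehyde
Product: 4 1,5-bis(benzyloxy)-3-bromo-2-methylbenzene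
Conditions: Et3SiH (2.5 equiv), CF3CO2H, CH2Cl2, 0 °C to rt
Reagents that add atoms: none
Why: Ionic hydrogenation (hydride transfer, ionisation of the 2,4-dialkoxybenzylic alcohol, second hydride transfer) takes the electron-rich aldehyde down to methyl and leaves the aryl bromide and the benzyl ethers alone.

Step 4
Reactants: 4 1,5-bis(benzyloxy)-3-bromo-2-methylbenzene
Product: 5 4,6-bis(benzyloxy)-2-bromo-3-methylbenzaldehyde
Conditions: POCl3, DMF, 0 °C to 80 °C; then H2O
Reagents that add atoms: N,N-dimethylformamide CN(C)C=O; water O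
Why: A second Vilsmeier–Haack formylation follows the same rule and enters the one remaining position para to an alkoxy group, between bromine and benzyloxy, which places C1 on C8a.

Step 5
Reactants: 5 4,6-bis(benzyloxy)-2-bromo-3-methylbenzaldehyde
Product: 6 [4,6-bis(benzyloxy)-2-bromo-3-methylphenyl]methanol
Conditions: NaBH4, MeOH/THF, 0 °C
Reagents that add atoms: none
Why: Borohydride reduction of the aldehyde gives the benzylic alcohol that becomes the C1H2–O2 unit, and nothing else in 5 is reducible under these conditions.

Step 6
Reactants: 6 [4,6-bis(benzyloxy)-2-bromo-3-methylphenyl]methanol; 7 (S)-2-(tert-butyldimethylsilyloxy)propanal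
Product: 11 tert-butyl{(1S)-1-[4,6-bis(benzyloxy)-7-methyl-1,3-dihydro-2-benzofuran-1-yl]ethoxy}dimethylsilane (both epimers at the ring carbon that is C3 of the target), via dilithio species 8 (not isolated), via dilithium dialkoxide 9 (not isolated), via benzylic mesylate 10 (not isolated)
Conditions: n-BuLi (2.1 equiv), THF, −78 °C; 7, −78 °C; MsCl (1.0 equiv), −78 °C to rt
Reagents that add atoms: none
Why: Deprotonation and bromine–lithium exchange give 8, whose 1,2-addition to the aldehyde (Felkin–Anh sense favoured) makes the temporary C4a–C3 bond, and mesylation of the less hindered primary alkoxide followed by intramolecular Williamson closure (5-exo-tet) gives the phthalan; the silyloxy carbon stays S, and the epimer mixture at C3 does not matter because C3 is flattened in step 9.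

Step 7
Reactants: 11 the silyl ether from step 6
Product: 12 (1S)-1-[4,6-bis(benzyloxy)-7-methyl-1,3-dihydro-2-benzofuran-1-yl]ethanol (both ring-carbon epimers)
Conditions: n-Bu4NF, THF, 0 °C to rt
Reagents that add atoms: none
Why: Fluoride-induced desilylation frees the secondary alcohol under non-acidic conditions, so the acid-sensitive dialkoxybenzylic ether and the carbinol configuration are untouched.

Step 8
Reactants: 12 (1S)-1-[4,6-bis(benzyloxy)-7-methyl-1,3-dihydro-2-benzofuran-1-yl]ethanol
Product: 13 (1S)-1-[4,6-bis(benzyloxy)-7-methyl-1,3-dihydro-2-benzofuran-1-yl]ethyl methanesulfonate (both ring-carbon epimers)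
Conditions: MsCl, Et3N, CH2Cl2, 0 °C
Reagents that add atoms: methanesulfonyl chloride CS(=O)(=O)Cl
Why: O-sulfonylation proceeds with retention and installs on C4 the leaving group that is used in organoaluminium-promoted pinacol-type shifts.

Step 9
Reactants: 13 (1S)-1-[4,6-bis(benzyloxy)-7-methyl-1,3-dihydro-2-benzofuran-1-yl]ethyl methanesulfonate
Product: 15 (3R,4S)-6,8-bis(benzyloxy)-3,4,5-trimethylisochroman, via oxocarbenium aluminate 14 (not isolated)
Conditions: AlMe3 (4 equiv), CH2Cl2, −78 °C to 0 °C; then H2O
Reagents that add atoms: trimethylaluminium C[Al](C)C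
Why: Proposed new method: AlMe3 binds the mesylate of 13 and, in the rotamer with C4–OMs antiperiplanar to C3–C4a, the aryl carbon C4a slides from C3 to C4 through a phenonium-like bridged transition state while a lone pair of O2 closes onto C3, which gives the six-membered oxocarbenium aluminate 14, and this ion pair then transfers a methyl group to C3. The closest known reaction types are the trialkylaluminium-promoted pinacol-type 1,2-aryl shift of lactate-derived beta-mesyloxy alcohols, the 1,2-aryl shift of alpha-sulfonyloxy acetals to 2-arylpropanoates and the C-methylation of cyclic oxocarbenium ions by AlMe3; what has not been shown is their union with a ring ether as the pushing oxygen, which turns the shift into a ring enlargement. The ring closes by 3-exo-tet attack of C4a on C4 followed by rupture of the old C4a–C3 bond, so the five-membered phthalan ring becomes the six-membered pyran ring (C1, O2, C3, C4, C4a, C8a) that holds the new C4a–C4 bond. C4 is set by inversion at the lactaldehyde-derived carbon (S mesylate to 4S), and C3 by attack of methyl anti to the C4 methyl group, which is held pseudoaxial by peri strain with the C5 methyl group, so the trans (3R,4S) isomer should result from either C3 epimer of 13. The step needs aryl migration to win over hydride shift from C3, over participation by O2 and over loss of H4 from 14: the flat five-membered ring holds C4 out of the arene plane above the p orbital of C4a, the migrating arene carries two ortho alkyl groups, a three-membered oxonium ion is strained, and the aluminate counter-ion delivers methyl within the ion pair. The low temperature and the modest Lewis acidity of AlMe3 should keep the benzylic C1–O2 bond and the benzyl ethers intact.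

Step 10
Reactants: 15 (3R,4S)-6,8-bis(benzyloxy)-3,4,5-trimethylisochroman
Product: 16 (3R,4S)-6,8-bis(benzyloxy)-3,4,5-trimethylisochroman-1-ol (lactol, both anomers)
Conditions: DDQ (1.1 equiv), CH2Cl2/H2O, 0 °C
Reagents that add atoms: water O
Why: DDQ abstracts hydride from C1, the only C–H that is both alpha to oxygen and ortho/para to the two alkoxy groups (the reaction type that cleaves 2,4-dialkoxybenzyl ethers), and water traps the cation as a hemiacetal that stays closed as the six-membered lactol, with C3 and C4 not involved.

Step 11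
Reactants: 16 (3R,4S)-6,8-bis(benzyloxy)-3,4,5-trimethylisochroman-1-ol
Product: 18 decarboxycitrinin, (3R,4S)-6-hydroxy-3,4,5-trimethyl-3,4-dihydroisochromen-8-one, via lactol diol 17 (not isolated)
Conditions: BCl3 (4 equiv), pentamethylbenzene (6 equiv), CH2Cl2, −78 °C; then H2O; concentration from toluene
Reagents that add atoms: none
Why: Lewis acid debenzylation with pentamethylbenzene as a non-basic benzyl cation scavenger is non-reductive, so the oxidation level of C1 is kept, and the para-hydroxy lactol 17 should lose water readily to give the vinylogous-acid quinone methide.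

Step 12
Reactants: 16 (3R,4S)-6,8-bis(benzyloxy)-3,4,5-trimethylisochroman-1-ol
Product: 19 (3R,4S)-6,8-bis(benzyloxy)-3,4,5-trimethylisochroman-1-one
Conditions: (n-Pr4N)[RuO4] (5 mol %), NMO, 4 Å molecular sieves, CH2Cl2, rt
Reagents that add atoms: none
Why: Ley–Griffith oxidation converts a lactol into the lactone under neutral conditions that spare the benzyl ethers, the electron-rich arene and both stereocentres.

Step 13
Reactants: 19 (3R,4S)-6,8-bis(benzyloxy)-3,4,5-trimethylisochroman-1-one
Product: 20 (3R,4S)-6,8-dihydroxy-3,4,5-trimethylisochroman-1-one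
Conditions: H2 (1 atm), 10% Pd/C, EtOAc, rt
Reagents that add atoms: none
Why: Hydrogenolysis removes both aryl benzyl ethers, and the lactone has no benzylic C–O bond that could be cleaved.

Step 14
Reactants: 20 (3R,4S)-6,8-dihydroxy-3,4,5-trimethylisochroman-1-one
Product: 21 (3R,4S)-7-[(dimethylamino)methyl]-6,8-dihydroxy-3,4,5-trimethylisochroman-1-one
Conditions: aq CH2O (1.1 equiv), aq Me2NH (1.1 equiv), EtOH, rt
Reagents that add atoms: formaldehyde C=O; dimethylamine CNC
Why: The Mannich reaction can only enter C7', the single free ring position, which lies between the two hydroxy groups as in the known aminomethylation of 2,4-dihydroxyaryl ketones.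

Step 15
Reactants: 21 (3R,4S)-7-[(dimethylamino)methyl]-6,8-dihydroxy-3,4,5-trimethylisochroman-1-one; 18 decarboxycitrinin
Product: 24 dicitrinone G, via methiodide 22 (not isolated), via ortho-quinone methide 23 (not isolated)
Conditions: MeI (1.0 equiv), THF, rt, then evaporation; 18 (1.0 equiv), K2CO3 (1.0 equiv), MeCN, 0 °C to rt; pH 4 buffer
Reagents that add atoms: none
Why: N-methylation makes trimethylamine the leaving group, mild base releases 23 by 1,4-elimination, and C7 of 18, the central carbon of the vinylogous acid (C6–OH, C8=O), adds in a Michael reaction of the kind known for 1,3-dicarbonyl compounds and ortho-quinone methides from Mannich bases, which re-aromatises the lactone half and neither forms nor touches a stereocentre.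

Compound list
1 | 5-bromoresorcinol | Oc1cc(O)cc(Br)c1 | starting material
2 | 1,3-bis(benzyloxy)-5-bromobenzene | Brc1cc(OCc2ccccc2)cc(OCc2ccccc2)c1 | intermediate
3 | 2,4-bis(benzyloxy)-6-bromobenzaldehyde | O=Cc1c(Br)cc(OCc2ccccc2)cc1OCc1ccccc1 | intermediate
4 | 1,5-bis(benzyloxy)-3-bromo-2-methylbenzene | Cc1c(Br)cc(OCc2ccccc2)cc1OCc1ccccc1 | intermediate
5 | 4,6-bis(benzyloxy)-2-bromo-3-methylbenzaldehyde | Cc1c(Br)c(C=O)c(OCc2ccccc2)cc1OCc1ccccc1 | intermediate
6 | [4,6-bis(benzyloxy)-2-bromo-3-methylphenyl]methanol | Cc1c(Br)c(CO)c(OCc2ccccc2)cc1OCc1ccccc1 | intermediate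
7 | (S)-2-(tert-butyldimethylsilyloxy)propanal | C[C@H](O[Si](C)(C)C(C)(C)C)C=O | starting material
8 | dilithio species of 6 (aryllithium and lithium alkoxide) | [Li]c1c(C)c(OCc2ccccc2)cc(OCc2ccccc2)c1CO[Li] | intermediate
9 | dilithium dialkoxide of the adduct of 8 and 7 (carbinol epimers) | C[C@H](O[Si](C)(C)C(C)(C)C)C(O[Li])c1c(C)c(OCc2ccccc2)cc(OCc2ccccc2)c1CO[Li] | intermediate
10 | primary benzylic mesylate of 9 (secondary lithium alkoxide) | C[C@H](O[Si](C)(C)C(C)(C)C)C(O[Li])c1c(C)c(OCc2ccccc2)cc(OCc2ccccc2)c1COS(C)(=O)=O | intermediate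
11 | tert-butyl{(1S)-1-[4,6-bis(benzyloxy)-7-methyl-1,3-dihydro-2-benzofuran-1-yl]ethoxy}dimethylsilane (ring-carbon epimers) | C[C@H](O[Si](C)(C)C(C)(C)C)C1OCc2c(OCc3ccccc3)cc(OCc3ccccc3)c(C)c21 | intermediate
12 | (1S)-1-[4,6-bis(benzyloxy)-7-methyl-1,3-dihydro-2-benzofuran-1-yl]ethanol (ring-carbon epimers) | C[C@H](O)C1OCc2c(OCc3ccccc3)cc(OCc3ccccc3)c(C)c21 | intermediate
13 | (1S)-1-[4,6-bis(benzyloxy)-7-methyl-1,3-dihydro-2-benzofuran-1-yl]ethyl methanesulfonate (ring-carbon epimers) | C[C@H](OS(C)(=O)=O)C1OCc2c(OCc3ccccc3)cc(OCc3ccccc3)c(C)c21 | intermediate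
14 | (4S)-6,8-bis(benzyloxy)-4,5-dimethyl-1,4-dihydroisochromen-2-ium trimethyl(mesyloxy)aluminate | Cc1c2c(C[O+]=C[C@H]2C)c(OCc2ccccc2)cc1OCc1ccccc1.C[Al-](C)(C)OS(C)(=O)=O | intermediate
15 | (3R,4S)-6,8-bis(benzyloxy)-3,4,5-trimethylisochroman | Cc1c2c(CO[C@H](C)[C@H]2C)c(OCc2ccccc2)cc1OCc1ccccc1 | intermediate
16 | (3R,4S)-6,8-bis(benzyloxy)-3,4,5-trimethylisochroman-1-ol (anomers) | Cc1c2c(C(O)O[C@H](C)[C@H]2C)c(OCc2ccccc2)cc1OCc1ccccc1 | intermediate
17 | (3R,4S)-3,4,5-trimethylisochroman-1,6,8-triol (anomers) | Cc1c2c(C(O)O[C@H](C)[C@H]2C)c(O)cc1O | intermediate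
18 | decarboxycitrinin, (3R,4S)-6-hydroxy-3,4,5-trimethyl-3,4-dihydroisochromen-8-one | CC1=C2C(=CO[C@H](C)[C@H]2C)C(=O)C=C1O | intermediate
19 | (3R,4S)-6,8-bis(benzyloxy)-3,4,5-trimethylisochroman-1-one | Cc1c2c(C(=O)O[C@H](C)[C@H]2C)c(OCc2ccccc2)cc1OCc1ccccc1 | intermediate
20 | (3R,4S)-6,8-dihydroxy-3,4,5-trimethylisochroman-1-one | Cc1c2c(C(=O)O[C@H](C)[C@H]2C)c(O)cc1O | intermediate
21 | (3R,4S)-7-[(dimethylamino)methyl]-6,8-dihydroxy-3,4,5-trimethylisochroman-1-one | Cc1c2c(C(=O)O[C@H](C)[C@H]2C)c(O)c(CN(C)C)c1O | intermediate
22 | [(3R,4S)-6,8-dihydroxy-3,4,5-trimethyl-1-oxoisochroman-7-yl]methyl(trimethyl)ammonium iodide | Cc1c2c(C(=O)O[C@H](C)[C@H]2C)c(O)c(C[N+](C)(C)C)c1O.[I-] | intermediate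
23 | (3R,4S)-8-hydroxy-3,4,5-trimethyl-7-methylidene-3,4-dihydroisochromene-1,6-dione (ortho-quinone methide) | CC1=C2C(=C(O)C(=C)C1=O)C(=O)O[C@H](C)[C@H]2C | intermediate
24 | dicitrinone G | CC1=C2C(=CO[C@H](C)[C@H]2C)C(=O)C(Cc2c(O)c(C)c3c(c2O)C(=O)O[C@H](C)[C@H]3C)=C1O | target

Total step count: 15.
Longest linear sequence: 14 steps (steps 1 to 10 and 12 to 15).

Steps most likely to fail

Step 9. Hydride migration from C3 may compete with aryl migration. O2 may participate, and the oxocarbenium ion may lose H4, which would erase C4. The Lewis acid may also ionise the benzylic C1–O2 bond. The fallback uses known chemistry, makes the C4a–C4 bond intermolecularly and closes the pyran ring at C1–C8a instead; it sets out from 4 and comes back at 15. Bromine–lithium exchange (n-BuLi, THF, −78 °C) would give [3,5-bis(benzyloxy)-2-methylphenyl]lithium F1. In the presence of BF3·OEt2 this opens (2S,3S)-2,3-dimethyloxirane with inversion to give (2S,3S)-3-[3,5-bis(benzyloxy)-2-methylphenyl]butan-2-ol F2. Mitsunobu inversion of the carbinol with 4-nitrobenzoic acid (PPh3, DIAD) would give (2R,3S)-3-[3,5-bis(benzyloxy)-2-methylphenyl]butan-2-yl 4-nitrobenzoate F3. Saponification (LiOH, THF/H2O) would give (2R,3S)-3-[3,5-bis(benzyloxy)-2-methylphenyl]butan-2-ol F4. An oxa-Pictet–Spengler closure with dimethoxymethane and BF3·OEt2 at C8a, which is para and ortho to the two alkoxy groups, would then give 15.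

Step 11. The Lewis acid may open the pyran ring, benzyl cations may alkylate the free position C7, and the liberated quinone methide may hydrate or oligomerise on concentration. The fallback deprotects first at the ether oxidation level and oxidises last; it sets out from 15 and comes back at 18. Hydrogenolysis (H2, 10% Pd/C, EtOAc) would give (3R,4S)-3,4,5-trimethylisochroman-6,8-diol F5. Dehydrogenation of this para-hydroxybenzylic ether with DDQ (1 equiv, dioxane, rt) would then give 18 directly.

Step 15. The ortho-quinone methide may self-condense, alkylation may occur at oxygen instead of C7, and base, water or amine may add at C1 of the quinone methide partner. The fallback joins the halves while both are aromatic and unveils the quinone methide last; it sets out from 15 (through F5, made as above) and 21 and comes back at 24. The resorcinol F5, whose only free ring position is C7, would capture 23 generated from 22 (MeI, then K2CO3, MeCN). This would give (3R,4S)-7-{[(3R,4S)-6,8-dihydroxy-3,4,5-trimethylisochroman-7-yl]methyl}-6,8-dihydroxy-3,4,5-trimethylisochroman-1-one F6. Oxidation of the isochroman C1–H with DDQ (1 equiv, dioxane, 0 °C) would then give 24.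

Further compounds
F1 | step 9 | [3,5-bis(benzyloxy)-2-methylphenyl]lithium | [Li]c1cc(OCc2ccccc2)cc(OCc2ccccc2)c1C
F2 | step 9 | (2S,3S)-3-[3,5-bis(benzyloxy)-2-methylphenyl]butan-2-ol | O[C@@H](C)[C@H](c1cc(OCc2ccccc2)cc(OCc2ccccc2)c1C)C
F3 | step 9 | (2R,3S)-3-[3,5-bis(benzyloxy)-2-methylphenyl]butan-2-yl 4-nitrobenzoate | O=C(O[C@H](C)[C@H](c1cc(OCc2ccccc2)cc(OCc2ccccc2)c1C)C)c1ccc(cc1)[N+](=O)[O-]
F4 | step 9 | (2R,3S)-3-[3,5-bis(benzyloxy)-2-methylphenyl]butan-2-ol | O[C@H](C)[C@H](c1cc(OCc2ccccc2)cc(OCc2ccccc2)c1C)C
F5 | step 11 | (3R,4S)-3,4,5-trimethylisochroman-6,8-diol | Cc1c2c(CO[C@H](C)[C@H]2C)c(O)cc1O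
F6 | step 15 | (3R,4S)-7-{[(3R,4S)-6,8-dihydroxy-3,4,5-trimethylisochroman-7-yl]methyl}-6,8-dihydroxy-3,4,5-trimethylisochroman-1-one | Cc1c2c(CO[C@H](C)[C@H]2C)c(O)c(Cc2c(O)c(C)c3c(c2O)C(=O)O[C@H](C)[C@H]3C)c1O
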